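**Retrosynthetic overview**

- The target is opened at its two ester C–O bonds and its acid-labile masks, giving 4-acetoxycinnamoyl chloride and a quinic acid core. In that core the C1 hydroxy acid is a spiro 2-tert-butyl-1,3-dioxolan-4-one, O3 is silylated and the trans-4,5-diol comes from an acetonide.
- The core is cut at C2–C3 and C1–C6 of the cyclohexane in one reductive [4+2] annulation. The four-carbon partner is an iodo aldehyde (C3 = CHO, C4/C5 in a trans-dioxolane, C6 = CH2I). The two-carbon partner is (R)-2-tert-butyl-5-methylidene-1,3-dioxolan-4-one (C2 = CH2, C1 = the ring carbon carrying O and C=O).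
- Enabling feature: C1 is an α-hydroxy acid carbon next to the C2 methylene, so C2=C1(O)(C=O) is a captodative radical acceptor whose adduct becomes an enolate. C3 is a carbinol (former aldehyde, hence a ketyl), C6 is a bare methylene (former CH2–I), and the trans C4/C5 diol can sit in a trans-fused dioxolane ring that folds C3 and C6 toward each other and forbids ether formation.
- The iodo aldehyde comes from (−)-2,3-O-isopropylidene-D-threitol (supplies C4 and C5). The alkene comes from (R)-lactic acid and pivalaldehyde (its acetal carbon controls C1).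
- Ring order: dioxolane (purchased) and dioxolanone (step 3) first, then the carbocycle in step 5 (spiro at C1). The endgame is silylation, acetonide removal, double acylation and acid unmasking.

Key step: step 5

Remark: ring positions are numbered as in quinic acid (C1 carries OH and CO2H, C3 the free secondary OH, C4 and C5 the ester oxygens). The target has the configuration of natural (−)-quinic acid, which fixes the D-threitol series for 1 and the (R)-series for 4.

**Route**

Step 1
Reactants: 1 (4R,5R)-2,2-dimethyl-1,3-dioxolane-4,5-dimethanol [(−)-2,3-O-isopropylidene-D-threitol]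
Product: 2 [(4R,5S)-5-(iodomethyl)-2,2-dimethyl-1,3-dioxolan-4-yl]methanol
Conditions: I2 (1.0 equiv), PPh3 (1.0 equiv), imidazole, THF, 0 °C to rt
Reagents that add atoms: iodine, II
Why: Appel iodination under stoichiometric control should give one mono-iodide because the two primary hydroxyls of the C2-symmetric diol are equivalent (di-iodide is separated and unreacted 1 recycled); no stereocentre is touched, and closure of 2 to a tetrahydrofuran would need a trans-fused bicycle.

Step 2
Reactants: 2 [(4R,5S)-5-(iodomethyl)-2,2-dimethyl-1,3-dioxolan-4-yl]methanol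
Product: 3 (4S,5S)-5-(iodomethyl)-2,2-dimethyl-1,3-dioxolane-4-carbaldehyde
Conditions: Dess–Martin periodinane, CH2Cl2, 0 °C to rt; used at once
Reagents that add atoms: none
Why: Dess–Martin oxidation of the primary alcohol should leave the primary iodide and the acetonide intact, and the α-centre already sits in the thermodynamically preferred trans-dioxolane, so epimerisation is not a concern.

Step 3
Reactants: 4 (R)-lactic acid; 5 pivalaldehyde
Product: 6 (2R,5R)-2-tert-butyl-5-methyl-1,3-dioxolan-4-one (cis)
Conditions: TsOH (cat.), pentane, reflux, Dean–Stark; crystallisation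
Reagents that add atoms: none
Why: Acid-catalysed acetalisation with azeotropic removal of water forms the 1,3-dioxolan-4-one; the new acetal centre is set under thermodynamic control with tert-butyl cis to methyl and the cis isomer is purified by crystallisation.

Step 4
Reactants: 6 (2R,5R)-2-tert-butyl-5-methyl-1,3-dioxolan-4-one
Product: 8 (2R)-2-tert-butyl-5-methylidene-1,3-dioxolan-4-one, via 5-bromo dioxolanone 7 (not isolated)
Conditions: NBS, AIBN (cat.), PhCF3, reflux; then Et3N, 0 °C to rt
Reagents that add atoms: none
Why: Wohl–Ziegler radical bromination at the captodative C5–H followed by E2 dehydrobromination should give the exocyclic alkene; the acetal stereocentre is not involved and now carries the chirality alone.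

Step 5
Reactants: 3 (4S,5S)-5-(iodomethyl)-2,2-dimethyl-1,3-dioxolane-4-carbaldehyde; 8 (2R)-2-tert-butyl-5-methylidene-1,3-dioxolan-4-one
Product: 10 4,5-O-isopropylidenequinic acid masked at C1 as the spiro (2R)-2-tert-butyl-1,3-dioxolan-4-one (3-OH free), via trivalent samarium alkoxide enolate 9 (not isolated)
Conditions: SmI2 (2.1 equiv), LiBr, THF, −78 °C (3 and 8 added slowly); then HMPA, −78 to 0 °C; aq NH4Cl
Reagents that add atoms: none
Why: Proposed new method: SmI2 (made more reducing toward C=O by LiBr) should reduce the aldehyde of 3 to a ketyl radical that adds through C3 to the CH2 terminus of the captodative alkene 8, and a second electron transfer should turn the dioxolanyl radical into the trivalent samarium enolate 9, whose masked carbonyl cannot be attacked by the C3 alkoxide; on addition of HMPA the enolate carbon C1 should displace the primary iodide at C6. The closest known reaction types are the samarium diiodide ketyl–acrylate reductive coupling for the first bond and, for the second, the trans-selective alkylation of 2-tert-butyl-1,3-dioxolan-4-one enolates and radical addition–polar cyclisation cascades; new is their merger into one [4+2] annulation that ends in the alkylation of a samarium enolate. The only ring closed is the cyclohexane, by a 6-exo-tet C-alkylation with the enolate double bond exocyclic to the new ring. C3 is set in the intermolecular radical step by approach of 8 anti to the C4–O bond of the dioxolane (polar 1,2-induction without chelation), which gives the 3,4-cis relation; C1 is set in the ring closure by the tert-butyl group on the acetal carbon, which shields one enolate face so that C6 enters trans to it, and allylic strain that keeps the carboxyl carbon equatorial in the chair transition state works in the same sense; C4 and C5 come unchanged from 1. The step needs electron transfer to C=O and not to C–I, secured by keeping HMPA out until the SmI2 is consumed at −78 °C, and C- rather than O-cyclisation, secured by the trans-fused dioxolane, which holds C3 and C6 gauche for the six-membered closure while attack of the C3 alkoxide on C6 would create a trans-fused five-membered ether.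

Step 6
Reactants: 10 4,5-O-isopropylidenequinic acid spiro-dioxolanone (3-OH free)
Product: 11 3-O-tert-butyldimethylsilyl ether of 10
Conditions: TBSOTf, 2,6-lutidine, CH2Cl2, −78 to 0 °C
Reagents that add atoms: tert-butyldimethylsilyl trifluoromethanesulfonate, CC(C)(C)[Si](C)(C)OS(=O)(=O)C(F)(F)F
Why: Silylation with a silyl triflate and a hindered pyridine base should protect the axial secondary alcohol, while acetonide and dioxolanone are inert to these conditions.

Step 7
Reactants: 11 3-O-TBS-4,5-O-isopropylidenequinic acid spiro-dioxolanone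
Product: 12 3-O-TBS-quinic acid spiro-dioxolanone with free 4,5-diol
Conditions: AcOH/H2O (4:1), rt
Reagents that add atoms: none
Why: Acid-catalysed acetal hydrolysis should cleave the strained trans-fused isopropylidene acetal much faster than the acylal-type dioxolanone or the secondary silyl ether, releasing only the 4,5-diol.

Step 8
Reactants: 13 (E)-4-acetoxycinnamic acid
Product: 14 (E)-4-acetoxycinnamoyl chloride
Conditions: (COCl)2, DMF (cat.), CH2Cl2, 0 °C to rt; evaporation
Reagents that add atoms: oxalyl chloride, O=C(Cl)C(=O)Cl
Why: Acid chloride formation through the Vilsmeier-type chloroiminium catalyst should leave the aryl acetate and the E-alkene untouched.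

Step 9
Reactants: 12 3-O-TBS-quinic acid spiro-dioxolanone 4,5-diol; 14 (E)-4-acetoxycinnamoyl chloride (3 equiv)
Product: 15 4,5-bis-O-[(E)-4-acetoxycinnamoyl]-3-O-TBS-quinic acid spiro-dioxolanone
Conditions: pyridine, DMAP (cat.), CH2Cl2, 0 °C to rt
Reagents that add atoms: none
Why: DMAP-catalysed acylation with excess acid chloride should esterify both equatorial secondary hydroxyls; O1, O3 and the carboxyl are blocked, so only O4 and O5 can react, and no stereocentre is touched.

Step 10
Reactants: 15 4,5-bis-O-[(E)-4-acetoxycinnamoyl]-3-O-TBS-quinic acid spiro-dioxolanone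
Product: 16 target
Conditions: 2 M aq HCl/THF (1:1), rt to 40 °C, dark
Reagents that add atoms: none
Why: Acid-catalysed hydrolysis should cleave the acylal C–O bond of the dioxolanone (freeing the 1-hydroxy acid and pivalaldehyde), the silyl ether and the two aryl acetates, all more labile than the alkyl cinnamate esters; no base is present, so acyl migration among O3, O4 and O5 should be suppressed.

**Compound list**

1 | (4R,5R)-2,2-dimethyl-1,3-dioxolane-4,5-dimethanol [(−)-2,3-O-isopropylidene-D-threitol] | OC[C@H]1OC(C)(C)O[C@@H]1CO | starting material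
2 | [(4R,5S)-5-(iodomethyl)-2,2-dimethyl-1,3-dioxolan-4-yl]methanol | OC[C@H]1OC(C)(C)O[C@@H]1CI | intermediate
3 | (4S,5S)-5-(iodomethyl)-2,2-dimethyl-1,3-dioxolane-4-carbaldehyde | O=C[C@H]1OC(C)(C)O[C@@H]1CI | intermediate
4 | (R)-lactic acid | C[C@@H](O)C(=O)O | starting material
5 | pivalaldehyde | CC(C)(C)C=O | starting material
6 | (2R,5R)-2-tert-butyl-5-methyl-1,3-dioxolan-4-one | C[C@H]1O[C@@H](C(C)(C)C)OC1=O | intermediate
7 | (2S,5S)-5-bromo-2-tert-butyl-5-methyl-1,3-dioxolan-4-one (bromine trans to tert-butyl) | C[C@@]1(Br)O[C@@H](C(C)(C)C)OC1=O | intermediate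
8 | (2R)-2-tert-butyl-5-methylidene-1,3-dioxolan-4-one | C=C1O[C@@H](C(C)(C)C)OC1=O | intermediate
9 | open-chain adduct as its bis(diiodosamarium) derivative: C3 alkoxide, dioxolanone enolate at C1, C6–I intact | IC[C@H]1OC(C)(C)O[C@@H]1[C@H](O[Sm](I)I)CC1=C(O[Sm](I)I)O[C@H](C(C)(C)C)O1 | intermediate
10 | 4,5-O-isopropylidenequinic acid with OH and CO2H of C1 tied as a spiro (2R)-2-tert-butyl-1,3-dioxolan-4-one; 3-OH free | CC1(C)O[C@@H]2[C@H](O)C[C@]3(O[C@@H](C(C)(C)C)OC3=O)C[C@H]2O1 | intermediate
11 | 3-O-tert-butyldimethylsilyl ether of 10 | CC1(C)O[C@@H]2[C@H](O[Si](C)(C)C(C)(C)C)C[C@]3(O[C@@H](C(C)(C)C)OC3=O)C[C@H]2O1 | intermediate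
12 | 3-O-TBS-quinic acid spiro (2R)-2-tert-butyl-1,3-dioxolan-4-one, free 4,5-diol | O[C@@H]1[C@H](O[Si](C)(C)C(C)(C)C)C[C@]2(O[C@@H](C(C)(C)C)OC2=O)C[C@H]1O | intermediate
13 | (E)-4-acetoxycinnamic acid | CC(=O)Oc1ccc(/C=C/C(=O)O)cc1 | starting material
14 | (E)-4-acetoxycinnamoyl chloride | CC(=O)Oc1ccc(/C=C/C(Cl)=O)cc1 | intermediate
15 | 4,5-bis-O-[(E)-4-acetoxycinnamoyl]-3-O-TBS-quinic acid spiro (2R)-2-tert-butyl-1,3-dioxolan-4-one | CC(=O)Oc1ccc(/C=C/C(=O)O[C@@H]2[C@H](O[Si](C)(C)C(C)(C)C)C[C@]3(O[C@@H](C(C)(C)C)OC3=O)C[C@H]2OC(=O)/C=C/c2ccc(OC(C)=O)cc2)cc1 | intermediate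
16 | (1S,3R,4R,5R)-1,3-dihydroxy-4,5-bis{[(E)-3-(4-hydroxyphenyl)prop-2-enoyl]oxy}cyclohexane-1-carboxylic acid | O=C(/C=C/c1ccc(O)cc1)O[C@@H]1[C@H](O)C[C@@](O)(C(=O)O)C[C@H]1OC(=O)/C=C/c1ccc(O)cc1 | target

**Step count and risks**

Total step count: 10. Longest linear sequence: 7 (steps 1, 2, 5, 6, 7, 9, 10).

Steps most likely to fail:

1. Step 5 (Proposed new method). The samarium enolate may be protonated, fragment or add to a second molecule of 8 faster than it alkylates the β-oxygenated primary iodide, so the ring would not close. The ketyl addition may also show poor facial selectivity at C3 if samarium chelates the dioxolane oxygen. Fallback: the two bond formations are separated and use known chemistry only. From 3 and 8, the reductive ketyl–olefin coupling is run with SmI2, LiBr and t-BuOH in THF at −78 °C and quenched cold, which should give the open-chain hydroxy dioxolanone (2R,5R)-2-tert-butyl-5-{(2R)-2-hydroxy-2-[(4R,5S)-5-(iodomethyl)-2,2-dimethyl-1,3-dioxolan-4-yl]ethyl}-1,3-dioxolan-4-one F1; C3 epimers can be separated here. Silylation with TBSOTf and 2,6-lutidine gives its silyl ether F2. The lithium enolate, made with LiN(iPr)2 in THF/DMPU at −78 °C, is then allowed to cyclise on warming by the known trans-selective intramolecular alkylation of such dioxolanone enolates. This gives 11 directly, where the route is rejoined.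

2. Step 10. The hindered acylal ring may hydrolyse too slowly, and during long exposure to aqueous acid a coumaroyl group may be cleaved or migrate toward O3. Fallback: the C1 mask is exchanged early for an ester that falls off under neutral conditions. From 11, alcoholysis with allyl alcohol and K2CO3 (cat.) should open the dioxolanone to allyl 3-O-TBS-4,5-O-isopropylidenequinate F3, with a free tertiary 1-OH. Aqueous acetic acid then frees the diol, allyl 3-O-TBS-quinate F4. Acylation with 14 (pyridine, DMAP; the tertiary hydroxyl is far less reactive) gives allyl 4,5-bis-O-(4-acetoxycinnamoyl)-3-O-TBS-quinate F5. Brief 1 M aq HCl/THF at rt removes the silyl ether and the aryl acetates to give the allyl ester of the target, F6. Pd(PPh3)4 with morpholine in THF then removes the allyl ester and delivers 16.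

3. Step 9. The second acylation at O4, which is flanked by the axial silyl ether, may stall, and the silyl group may migrate from O3 to O4 under the basic conditions. Fallback: the cinnamoyl esters are assembled on the diol through a different bond. From 12, heating with Meldrum's acid in toluene (neutral, small acylating agent) should give the bis(hydrogen malonate) F7. Knoevenagel–Doebner condensation with 4-hydroxybenzaldehyde (pyridine, piperidine cat.) then builds both E-coumaroyl esters with free phenols, giving the 3-O-TBS spiro-dioxolanone derivative of the target, F8. The acid hydrolysis of step 10 converts F8 into 16.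

Further compounds

F1 | step 5 | (2R,5R)-2-tert-butyl-5-{(2R)-2-hydroxy-2-[(4R,5S)-5-(iodomethyl)-2,2-dimethyl-1,3-dioxolan-4-yl]ethyl}-1,3-dioxolan-4-one | IC[C@H]1OC(C)(C)O[C@@H]1[C@H](O)C[C@H]1O[C@@H](C(C)(C)C)OC1=O
F2 | step 5 | tert-butyldimethylsilyl ether of F1 | IC[C@H]1OC(C)(C)O[C@@H]1[C@H](O[Si](C)(C)C(C)(C)C)C[C@H]1O[C@@H](C(C)(C)C)OC1=O
F3 | step 10 | allyl 3-O-TBS-4,5-O-isopropylidenequinate | CC1(C)O[C@@H]2[C@H](O[Si](C)(C)C(C)(C)C)C[C@@](O)(C(=O)OCC=C)C[C@H]2O1
F4 | step 10 | allyl 3-O-TBS-quinate | O[C@@H]1[C@H](O[Si](C)(C)C(C)(C)C)C[C@@](O)(C(=O)OCC=C)C[C@H]1O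
F5 | step 10 | allyl 4,5-bis-O-[(E)-4-acetoxycinnamoyl]-3-O-TBS-quinate | CC(=O)Oc1ccc(/C=C/C(=O)O[C@@H]2[C@H](O[Si](C)(C)C(C)(C)C)C[C@@](O)(C(=O)OCC=C)C[C@H]2OC(=O)/C=C/c2ccc(OC(C)=O)cc2)cc1
F6 | step 10 | allyl ester of the target | O=C(/C=C/c1ccc(O)cc1)O[C@@H]1[C@H](O)C[C@@](O)(C(=O)OCC=C)C[C@H]1OC(=O)/C=C/c1ccc(O)cc1
F7 | step 9 | 4,5-bis-O-(carboxyacetyl)-3-O-TBS-quinic acid spiro (2R)-2-tert-butyl-1,3-dioxolan-4-one | OC(=O)CC(=O)O[C@@H]1[C@H](O[Si](C)(C)C(C)(C)C)C[C@]2(O[C@@H](C(C)(C)C)OC2=O)C[C@H]1OC(=O)CC(=O)O
F8 | step 9 | 3-O-TBS spiro (2R)-2-tert-butyl-1,3-dioxolan-4-one derivative of the target | O=C(/C=C/c1ccc(O)cc1)O[C@@H]1[C@H](O[Si](C)(C)C(C)(C)C)C[C@]2(O[C@@H](C(C)(C)C)OC2=O)C[C@H]1OC(=O)/C=C/c1ccc(O)cc1
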